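Slowness was my starting point. Z takes up a Z.X with a half-life of 1.2 d at the charged amounts, while Z captures X in a time of 1.37 h, so I reckoned in two stages, the second fed by what the first left over.

Z 0.050 M; X 0.0500 M; J 0.0125 M (in portions, 4); time 3.0 d; the portions of J follow each other after 15 min, the first at the start

    Z + Z.X → Z.Z.X (k1 = 0.471 M⁻¹ h⁻¹)
    X + J → X.J (k2 = 0.747 M⁻¹ h⁻¹)
    Z ⇌ D (K3 = 2.46, k3 = 0.0166 h⁻¹)
    X → L (k4 = 0.178 h⁻¹)
    Z + X → Z.X (k5 = 14.6 M⁻¹ h⁻¹)

- percentages count the Z that a species holds: one Z.Z.X counts as two
- the reaction counts as stopped when no species that holds the Z changes by six tenths of a point or more over the second half of the time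
- run time (flask): 3.0 d

* the state of affairs at 3.0 d: stopped, and by what, or still going (it is still moving / forward and back rates have come level / all of Z has reacted)
* the Z.X standing at 3.0 d, as a percentage of the Z charged
* the Z.Z.X standing at 3.0 d, as a percentage of the Z charged

Z.X starts upward at 0.0365 M h⁻¹, but X also leaks to L, and each X lost per X captured is κ/[Z]. I call κ = 0.0122 M the crossing level, the [Z] at which X goes to L as fast as into Z.X; [Z]/κ is the selectivity factor, 4.10 at the start. I set J aside, since its pull on X is 0.00934 h⁻¹ even at the whole charge, against 0.178 h⁻¹. I set D aside for this first stage, since Z reaches it in 60.2 h. Summing the leak as [Z] falls: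

[L] = κ ln(0.050 M / [Z])

Z and X are charged equally, so once X has gone, [L] equals the spare [Z]:

[Z] = κ ln(0.050 M / [Z])

Averaging each trial with what the right side returns, from κ, gave 0.0147 M, then 0.0148 M. So Z.X should reach a knee near 70.4 % within hours, the last X dying away in a time of 2.54 h.

After the knee D can no longer be set aside: Z reaches it in 60.2 h, about the same as the 60.3 h in which spare Z joins Z.X. The run is 1.19 such times long, so I expected it still moving. Z.X slopes down towards 40.8 % and Z.Z.X climbs towards 59.2 %, and my reckoning goes no further than these bounds.

The forecast went further, to single values: it is still moving, Z.X 50 % (44 % to 56 %) and Z.Z.X 29 % (23 % to 35 %), on the ground “that Z and D slowly convert Z.X into Z.Z.X”.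

The simulation gave it is still moving, with Z.X 54.8 % and Z.Z.X 27.3 %, both inside the forecast's ranges. Z.Z.X rose from 20.0 % at 1.50 d to 27.3 % at 3.00 d. Held against my ceiling, that reading is 46.1 % of the way.

The neighbour flask charged with 0.013 M of X holds [Z] above κ while X lasts, so the crossing level gives captures worth 20.9 % of the Z charged. The simulation of that neighbour flask gives Z.X 9.48 % and Z.Z.X 21.3 %, and Z.X plus half of Z.Z.X makes 20.1 %.

The constants were drawn at random within sensible limits; what happens was integrated by code.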